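Ring B, the 4,5-disubstituted catechol, is the target of the disconnection: its hydroxyl-bearing carbons C4′ and C5′ sit opposite C1′ (bonded to ring A) and C2′ (bearing the CH2CH2 bridge), so the ring divides into an O–C=C–O two-carbon unit and a 2,3-disubstituted butadiene. A thermal Diels–Alder reaction of vinylene carbonate with that diene forms C3′–C4′ and C5′–C6′ and closes ring B in one operation; oxidation of the derived cis-diol then aromatises it to the catechol without a separate dehydrogenation. The diene carries ring A as its acetonide and the 3-methoxyphenethyl chain, and comes from an aryl alkyne by ethylene enyne metathesis.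

Key step: step 7

Remark on the chemistry: ring A is the catechol ring with the biaryl bond next to a hydroxyl group and ring B carries the primed biphenyl locants; the target is achiral; diethyl (3-methoxybenzyl)phosphonate is taken as a catalogue reagent.

Step 1
Reactants: 1 3-bromo-4,5-dihydroxybenzaldehyde
Product: 2 7-bromo-2,2-dimethyl-1,3-benzodioxole-5-carbaldehyde
Conditions: Me2C(OMe)2, TsOH·H2O (cat.), toluene, reflux, MeOH removed (Soxhlet, 4 Å MS); 1 M HCl/THF work-up, rt
Reagents that add atoms: 2,2-dimethoxypropane, COC(C)(C)OC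
Why: Acid-catalysed trans-ketalisation (acetonide formation) closes the five-membered 2,2-dimethylbenzodioxole as methanol is removed, and the brief aqueous acid work-up returns any aldehyde dimethyl acetal to the free aldehyde without opening the far more robust aryl ketal.

Step 2
Reactants: 2 7-bromo-2,2-dimethyl-1,3-benzodioxole-5-carbaldehyde; 3 diethyl (3-methoxybenzyl)phosphonate
Product: 5 4-bromo-6-[(E)-2-(3-methoxyphenyl)ethenyl]-2,2-dimethyl-1,3-benzodioxole, via potassium phosphonate carbanion 4 (not isolated)
Conditions: 3, KOt-Bu, THF, 0 °C; then 2, 0 °C to rt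
Reagents that add atoms: none
Why: Horner–Wadsworth–Emmons olefination, in which the benzylic phosphonate carbanion adds to the non-enolisable aryl aldehyde and eliminates diethyl phosphate to give the E-stilbene, the aryl bromide and the ketal being inert to KOt-Bu (the alkene geometry is erased in step 3).

Step 3
Reactants: 5 4-bromo-6-[(E)-2-(3-methoxyphenyl)ethenyl]-2,2-dimethyl-1,3-benzodioxole
Product: 6 4-bromo-6-[2-(3-methoxyphenyl)ethyl]-2,2-dimethyl-1,3-benzodioxole
Conditions: TsNHNH2 (excess), NaOAc, DME/H2O, reflux
Reagents that add atoms: none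
Why: Diimide reduction, in which HN=NH released from the sulfonyl hydrazide transfers two hydrogens to the C=C bond through a concerted cyclic transition state and cannot cleave the aryl C–Br bond that a palladium-catalysed hydrogenation would endanger, while the acetate buffer protects the ketal.

Step 4
Reactants: 7 propargyl bromide (3-bromoprop-1-yne); 8 3-methoxybenzyl bromide
Product: 10 1-(but-3-yn-1-yl)-3-methoxybenzene, via allenylmagnesium bromide 9 (not isolated)
Conditions: 7, Mg, HgCl2 (cat.), Et2O, 0 °C; then 8, Et2O, 0 °C to reflux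
Reagents that add atoms: none
Why: Grignard alkylation in which the reagent, present largely as allenylmagnesium bromide, attacks the reactive benzylic bromide through its γ-carbon (SE2′) and so delivers the terminal homopropargyl arene.

Step 5
Reactants: 6 4-bromo-6-[2-(3-methoxyphenyl)ethyl]-2,2-dimethyl-1,3-benzodioxole; 10 1-(but-3-yn-1-yl)-3-methoxybenzene
Product: 11 4-[4-(3-methoxyphenyl)but-1-yn-1-yl]-6-[2-(3-methoxyphenyl)ethyl]-2,2-dimethyl-1,3-benzodioxole
Conditions: PdCl2(MeCN)2 (3 mol%), XPhos (9 mol%), Cs2CO3, MeCN, 80 °C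
Reagents that add atoms: none
Why: Copper-free Sonogashira coupling, in which the bulky electron-rich biarylphosphine drives oxidative addition of the electron-rich, ortho-oxygenated aryl bromide to zerovalent palladium, Cs2CO3 deprotonates the palladium-bound alkyne, and the absence of copper suppresses Glaser dimerisation of 10.

Step 6
Reactants: 11 4-[4-(3-methoxyphenyl)but-1-yn-1-yl]-6-[2-(3-methoxyphenyl)ethyl]-2,2-dimethyl-1,3-benzodioxole
Product: 12 4-[5-(3-methoxyphenyl)-3-methylidenepent-1-en-2-yl]-6-[2-(3-methoxyphenyl)ethyl]-2,2-dimethyl-1,3-benzodioxole (the 2-aryl-3-(3-methoxyphenethyl)buta-1,3-diene)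
Conditions: ethylene (1 atm), second-generation Grubbs catalyst (H2IMes)(PCy3)Cl2Ru=CHPh (10 mol%), toluene, 80 °C
Reagents that add atoms: ethylene, C=C
Why: Cross enyne metathesis with ethylene, in which the ruthenium methylidene adds across the alkyne to a ruthenacyclobutene that opens to a vinylcarbene and is turned over by ethylene, so each alkyne carbon ends up carrying a CH2= group; internal aryl/alkyl alkynes are established substrates and no regiochemical question arises.

Step 7
Reactants: 12 4-[5-(3-methoxyphenyl)-3-methylidenepent-1-en-2-yl]-6-[2-(3-methoxyphenyl)ethyl]-2,2-dimethyl-1,3-benzodioxole; 13 vinylene carbonate (1,3-dioxol-2-one)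
Product: 14 cis-5-{6-[2-(3-methoxyphenyl)ethyl]-2,2-dimethyl-1,3-benzodioxol-4-yl}-6-[2-(3-methoxyphenyl)ethyl]-3a,4,7,7a-tetrahydro-1,3-benzodioxol-2-one (racemic)
Conditions: 13 (10 equiv), BHT (cat.), o-xylene, sealed tube, 170 °C
Reagents that add atoms: none
Why: Concerted, thermally allowed [4πs+2πs] Diels–Alder cycloaddition between the s-cis conformer of diene 12 and the C=C bond of 13, the closest known reaction type being the thermal addition of vinylene carbonate to 2,3-dialkyl- and 2,3-diarylbutadienes. Ring B closes as a six-membered carbocycle by intermolecular cycloaddition, both σ-bonds (diene CH2 termini to the two oxygen-bearing carbons) being made in the same step. The two new stereocentres are the ring-fusion carbons, and their cis relationship is dictated by the Z geometry locked in the five-membered ring of 13 together with suprafacial addition; the product is racemic because neither partner is chiral. No regio- or endo/exo selectivity is at stake, since 13 is C2v-symmetric and the diene termini are unsubstituted CH2 groups. What the step needs is chemoselectivity for cross-cycloaddition over dimerisation or polymerisation of the diene, which is secured by the large excess of 13, the radical inhibitor and the ortho-oxygenated aryl group, which twists out of the diene plane and shields it without blocking the s-cis geometry.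

Step 8
Reactants: 14 cis-fused cyclohexene carbonate
Product: 15 cis-4-{6-[2-(3-methoxyphenyl)ethyl]-2,2-dimethyl-1,3-benzodioxol-4-yl}-5-[2-(3-methoxyphenyl)ethyl]cyclohex-4-ene-1,2-diol (racemic)
Conditions: NaOH (1 M aq.), 1,4-dioxane, rt
Reagents that add atoms: none
Why: Saponification of the five-membered cyclic carbonate by acyl–oxygen cleavage releases the diol with both C–O bonds, and hence the cis configuration, untouched, while the ketal, the aryl ethers and the tetrasubstituted alkene are inert to aqueous hydroxide.

Step 9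
Reactants: 15 cis-cyclohex-4-ene-1,2-diol
Product: 17 4-{6-[2-(3-methoxyphenyl)ethyl]-2,2-dimethyl-1,3-benzodioxol-4-yl}-5-[2-(3-methoxyphenyl)ethyl]benzene-1,2-diol, via cyclohex-4-ene-1,2-dione 16 (not isolated)
Conditions: DMSO, (CF3CO)2O, CH2Cl2, −78 °C; 15; then Et3N, −78 °C to rt
Reagents that add atoms: none
Why: Twofold Swern oxidation (DMSO activated by trifluoroacetic anhydride), established for cyclic cis-1,2-diols as a route to 1,2-diones without C–C cleavage; dione 16 has doubly activated α-CH2 groups and enolises twice under Et3N to the aromatic catechol, which removes both stereocentres.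

Step 10
Reactants: 17 ring B catechol with ring A acetonide
Product: 18 isoplagilin, 2′,5-bis[2-(3-methoxyphenyl)ethyl]-[1,1′-biphenyl]-2,3,4′,5′-tetrol
Conditions: TFA/H2O (9:1), CH2Cl2, 0 °C to rt, under Ar
Reagents that add atoms: none
Why: Acid-catalysed ketal hydrolysis, in which protonation and opening of the 2,2-dimethylbenzodioxole through the tertiary oxocarbenium ion release acetone and the ring A catechol, while the aryl methyl ethers are stable to aqueous trifluoroacetic acid.

Compound list
1 | 3-bromo-4,5-dihydroxybenzaldehyde | O=Cc1cc(O)c(O)c(Br)c1 | starting material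
2 | 7-bromo-2,2-dimethyl-1,3-benzodioxole-5-carbaldehyde | O=Cc1cc(Br)c2OC(C)(C)Oc2c1 | intermediate
3 | diethyl (3-methoxybenzyl)phosphonate | CCOP(=O)(OCC)Cc1cccc(OC)c1 | starting material
4 | potassium phosphonate carbanion (potassium salt of deprotonated 3) | CCOP(=O)(OCC)[CH-]c1cccc(OC)c1.[K+] | intermediate (not isolated)
5 | 4-bromo-6-[(E)-2-(3-methoxyphenyl)ethenyl]-2,2-dimethyl-1,3-benzodioxole | COc1cccc(/C=C/c2cc(Br)c3OC(C)(C)Oc3c2)c1 | intermediate
6 | 4-bromo-6-[2-(3-methoxyphenyl)ethyl]-2,2-dimethyl-1,3-benzodioxole | COc1cccc(CCc2cc(Br)c3OC(C)(C)Oc3c2)c1 | intermediate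
7 | propargyl bromide (3-bromoprop-1-yne) | C#CCBr | starting material
8 | 3-methoxybenzyl bromide | COc1cccc(CBr)c1 | starting material
9 | allenylmagnesium bromide (propargyl Grignard reagent) | C=C=C[Mg]Br | intermediate (not isolated)
10 | 1-(but-3-yn-1-yl)-3-methoxybenzene | C#CCCc1cccc(OC)c1 | intermediate
11 | 4-[4-(3-methoxyphenyl)but-1-yn-1-yl]-6-[2-(3-methoxyphenyl)ethyl]-2,2-dimethyl-1,3-benzodioxole | COc1cccc(CCC#Cc2cc(CCc3cccc(OC)c3)cc3OC(C)(C)Oc23)c1 | intermediate
12 | 4-[5-(3-methoxyphenyl)-3-methylidenepent-1-en-2-yl]-6-[2-(3-methoxyphenyl)ethyl]-2,2-dimethyl-1,3-benzodioxole | C=C(CCc1cccc(OC)c1)C(=C)c1cc(CCc2cccc(OC)c2)cc2OC(C)(C)Oc12 | intermediate (key-step precursor)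
13 | vinylene carbonate (1,3-dioxol-2-one) | O=C1OC=CO1 | starting material
14 | cis-5-{6-[2-(3-methoxyphenyl)ethyl]-2,2-dimethyl-1,3-benzodioxol-4-yl}-6-[2-(3-methoxyphenyl)ethyl]-3a,4,7,7a-tetrahydro-1,3-benzodioxol-2-one, racemic (one enantiomer drawn) | O=C1O[C@H]2CC(CCc3cccc(OC)c3)=C(c3cc(CCc4cccc(OC)c4)cc4OC(C)(C)Oc34)C[C@H]2O1 | intermediate (key-step product)
15 | cis-4-{6-[2-(3-methoxyphenyl)ethyl]-2,2-dimethyl-1,3-benzodioxol-4-yl}-5-[2-(3-methoxyphenyl)ethyl]cyclohex-4-ene-1,2-diol, racemic (one enantiomer drawn) | O[C@H]1CC(CCc2cccc(OC)c2)=C(c2cc(CCc3cccc(OC)c3)cc3OC(C)(C)Oc23)C[C@H]1O | intermediate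
16 | 4-{6-[2-(3-methoxyphenyl)ethyl]-2,2-dimethyl-1,3-benzodioxol-4-yl}-5-[2-(3-methoxyphenyl)ethyl]cyclohex-4-ene-1,2-dione | O=C1CC(CCc2cccc(OC)c2)=C(c2cc(CCc3cccc(OC)c3)cc3OC(C)(C)Oc23)CC1=O | intermediate (not isolated)
17 | 4-{6-[2-(3-methoxyphenyl)ethyl]-2,2-dimethyl-1,3-benzodioxol-4-yl}-5-[2-(3-methoxyphenyl)ethyl]benzene-1,2-diol | Oc1cc(CCc2cccc(OC)c2)c(-c2cc(CCc3cccc(OC)c3)cc3OC(C)(C)Oc23)cc1O | intermediate
18 | isoplagilin, 2′,5-bis[2-(3-methoxyphenyl)ethyl]-[1,1′-biphenyl]-2,3,4′,5′-tetrol (achiral) | COc1cccc(CCc2cc(O)c(O)c(-c3cc(O)c(O)cc3CCc3cccc(OC)c3)c2)c1 | target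

Total step count: 10. Longest linear sequence: 9 steps (steps 1, 2, 3, 5, 6, 7, 8, 9, 10); step 4 is a one-step side branch.

Steps most likely to fail

Step 7. Vinylene carbonate is a sluggish dienophile, so thermal dimerisation or polymerisation of the diene may outrun the cycloaddition at the temperature required. The fallback installs the two oxygens after ring closure. Setting out from 12, a Diels–Alder reaction with the much more reactive acetylene equivalent (E)-1,2-bis(phenylsulfonyl)ethylene (toluene, 110 °C) should give the trans-4,5-bis(phenylsulfonyl)cyclohexene F1. Reductive elimination of both sulfonyl groups with sodium amalgam (NaH2PO4, MeOH/THF, −20 °C) should give the cyclohexa-1,4-diene F2, to be handled under argon to prevent aromatisation by air. Dihydroxylation with OsO4 (cat.) and N-methylmorpholine N-oxide in acetone/H2O should then take the cis-disubstituted C=C in preference to the hindered tetrasubstituted one and deliver the cis-diol 15, where the route is rejoined at step 9.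

Step 6. The ruthenium vinylcarbene may be held as a chelate by the neighbouring ketal oxygen, or the hindered alkyne may react so slowly that the catalyst decomposes before full conversion. The fallback builds the diene by carbonyl olefination. Setting out from 11, oxidation of the alkyne with PdCl2 (cat.) in DMSO at 140 °C should give the 1,2-dione F3, and twofold Wittig methylenation with excess Ph3P=CH2 (THF, 0 °C to rt) should give diene 12, which re-enters the route at step 7.

Step 9. The oxidation may stop at the ketol stage, or activated DMSO may react on with the newly formed catechol (ortho-methylthiomethylation). The fallback uses a hypervalent iodine oxidant and accepts over-oxidation. Setting out from 15, IBX (excess, DMSO, rt) should take the diol through the dione, without C–C cleavage, on to the ortho-quinone F4, and reduction with aqueous Na2S2O4 during work-up should give catechol 17, which re-enters the route at step 10.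

Further compounds
F1 | step 7 | trans-4-{6-[2-(3-methoxyphenyl)ethyl]-2,2-dimethyl-1,3-benzodioxol-4-yl}-5-[2-(3-methoxyphenyl)ethyl]-1,2-bis(phenylsulfonyl)cyclohex-4-ene, racemic (trans-4,5-bis(phenylsulfonyl)cyclohexene) | O=S(=O)(c1ccccc1)[C@@H]1CC(CCc2cccc(OC)c2)=C(c2cc(CCc3cccc(OC)c3)cc3OC(C)(C)Oc23)C[C@H]1S(=O)(=O)c1ccccc1
F2 | step 7 | 4-{2-[2-(3-methoxyphenyl)ethyl]cyclohexa-1,4-dien-1-yl}-6-[2-(3-methoxyphenyl)ethyl]-2,2-dimethyl-1,3-benzodioxole (cyclohexa-1,4-diene) | C1=CCC(CCc2cccc(OC)c2)=C(c2cc(CCc3cccc(OC)c3)cc3OC(C)(C)Oc23)C1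
F3 | step 6 | 1-{6-[2-(3-methoxyphenyl)ethyl]-2,2-dimethyl-1,3-benzodioxol-4-yl}-4-(3-methoxyphenyl)butane-1,2-dione (1,2-dione) | COc1cccc(CCC(=O)C(=O)c2cc(CCc3cccc(OC)c3)cc3OC(C)(C)Oc23)c1
F4 | step 9 | 4-{6-[2-(3-methoxyphenyl)ethyl]-2,2-dimethyl-1,3-benzodioxol-4-yl}-5-[2-(3-methoxyphenyl)ethyl]cyclohexa-3,5-diene-1,2-dione (ortho-quinone) | O=C1C=C(CCc2cccc(OC)c2)C(c2cc(CCc3cccc(OC)c3)cc3OC(C)(C)Oc23)=CC1=O
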